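**Retrosynthetic overview**
- The target 13 comes from tribenzyl ether 12 by hydrogenolysis of the three benzyl ethers on the apigenin half.
- Ring C of the acacetin half of 12 (O1, C2, C3, C4, C4a, C8a) is cut at C4–C4a and O1–C2, giving phloroglucinol 9 and β-ketoester 8. The interflavone bond C3–C6'' is already the α-carbon–aryl bond of 8.
- The strategy rests on ring A of the acacetin half (C4a, C5–C8, C8a with O1, 5-OH and 7-OH). This is the oxygen pattern of threefold-symmetric phloroglucinol, so every C–H/OH pair gives the same 5,7-dihydroxy ring A and the triol is used unprotected.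
- Ketoester 8 comes from C-aroylation of arylacetate 5 with 4-methoxybenzoyl chloride 6. Ester 5 comes from palladium-catalysed coupling of 6-iodide 4 with a Reformatsky reagent. Iodide 4 comes from apigenin 1 by 7,4'-dibenzylation, 5-OH-directed C6 iodination and 5-O-benzylation.
- Ring order: the three apigenin rings are bought intact; the only ring formed is acacetin ring C, in step 6.

Key step: step 6

Remark: the target has no stereocentre and its SMILES carries no axial descriptor, so the hindered C3–C6'' axis is left uncontrolled.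

**Step 1**
Reactants: 1 apigenin
Product: 2 7-(benzyloxy)-2-[4-(benzyloxy)phenyl]-5-hydroxy-4H-chromen-4-one (7,4'-di-O-benzylapigenin)
Conditions: BnBr (2.1 equiv), K2CO3 (2.5 equiv), DMF, rt
Reagents that add atoms: benzyl bromide, BrCc1ccccc1
Why: Williamson etherification in which the 7- and 4'-phenoxides are alkylated, while the 5-OH, hydrogen-bonded to the C4 carbonyl, should stay free with a limited amount of bromide at room temperature.

**Step 2**
Reactants: 2 7,4'-di-O-benzylapigenin
Product: 3 7-(benzyloxy)-2-[4-(benzyloxy)phenyl]-5-hydroxy-6-iodo-4H-chromen-4-one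
Conditions: BnNMe3·ICl2 (1.1 equiv), CaCO3, CH2Cl2–MeOH, rt
Reagents that add atoms: benzyltrimethylammonium dichloroiodate, C[N+](C)(C)Cc1ccccc1.Cl[I-]Cl
Why: Electrophilic aromatic iodination in which the free, chelated 5-OH of a 5-hydroxy-7-alkoxyflavone directs the iodonium equivalent to C6 (ortho to the phenol) rather than C8, with CaCO3 taking up the HCl so the benzyl ethers survive.

**Step 3**
Reactants: 3 6-iodo-7,4'-di-O-benzylapigenin
Product: 4 5,7-bis(benzyloxy)-2-[4-(benzyloxy)phenyl]-6-iodo-4H-chromen-4-one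
Conditions: BnBr (1.5 equiv), K2CO3 (3 equiv), DMF, 70 °C
Reagents that add atoms: benzyl bromide, BrCc1ccccc1
Why: Williamson etherification of the chelated, iodine-flanked 5-OH, which needs heat and excess bromide; benzylating only at this point keeps the phenol free for the C6-directing iodination of step 2.

**Step 4**
Reactants: 4 5,7,4'-tri-O-benzyl-6-iodoapigenin
Product: 5 ethyl 2-{5,7-bis(benzyloxy)-2-[4-(benzyloxy)phenyl]-4-oxo-4H-chromen-6-yl}acetate
Conditions: BrCH2CO2Et (3 equiv), Zn dust (Me3SiCl-activated), THF, 40 °C; then 4, Pd2(dba)3 (2.5 mol %), XPhos (10 mol %), THF, 65 °C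
Reagents that add atoms: ethyl bromoacetate, BrCC(=O)OCC, used as its zinc reagent bromo(2-ethoxy-2-oxoethyl)zinc, CCOC(=O)C[Zn]Br
Why: Palladium-catalysed Negishi-type coupling of a Reformatsky reagent (α-arylation of an ester through its zinc enolate), in which the bulky biarylphosphine lets zerovalent palladium insert into the di-ortho-alkoxy aryl iodide and drives reductive elimination, while the mild zinc enolate leaves the flavone carbonyl and the benzyl ethers alone.

**Step 5**
Reactants: 5 ethyl (tri-O-benzylapigenin-6-yl)acetate; 6 4-methoxybenzoyl chloride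
Product: 8 ethyl 2-{5,7-bis(benzyloxy)-2-[4-(benzyloxy)phenyl]-4-oxo-4H-chromen-6-yl}-3-(4-methoxyphenyl)-3-oxopropanoate (racemic, enolisable), via lithium ester enolate 7 (not isolated)
Conditions: LiN(SiMe3)2 (2.2 equiv), THF, −78 °C; then 6 (1.3 equiv), −78 → −20 °C; aq NH4Cl
Reagents that add atoms: none
Why: Claisen-type C-acylation of a lithium ester enolate with an aroyl chloride, in which LiN(SiMe3)2 deprotonates the arylacetate but not the flavone C3–H and the second equivalent converts the β-ketoester into its enolate, which stops further acylation; the α-carbon is enolisable and needs no stereocontrol.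

**Step 6**
Reactants: 8 β-ketoester; 9 phloroglucinol (anhydrous)
Product: 12 3-{5,7-bis(benzyloxy)-2-[4-(benzyloxy)phenyl]-4-oxo-4H-chromen-6-yl}-5,7-dihydroxy-2-(4-methoxyphenyl)-4H-chromen-4-one, via aroylketene 10 (not isolated), via acylphloroglucinol diketone 11 (not isolated)
Conditions: 9 (3 equiv), minimal Ph2O, 240 °C, argon stream to sweep out EtOH and H2O, 45–90 min
Reagents that add atoms: none
Why: At 240 °C ketoester 8 should lose ethanol to aroylketene 10, which acylates a ring carbon of phloroglucinol (directly, or after reversible O-acylation and return to the ketene) to give the chelated 2-acylphloroglucinol 11 and with it the C4–C4a bond. The flanking phenol of 11 then adds to the anisyl ketone in a 6-exo-trig closure and the hemiketal loses water, which forms O1–C2 and the C2=C3 bond of ring C; the closest known reaction type is the Mentzer (acid-free, thermal) chromone synthesis of 5,7-dihydroxyflavones from phloroglucinol and α-substituted aroylacetic esters. No stereocentre is created. The selectivity needed is chromone over coumarin, which the absence of acid and the hindered, electron-rich anisyl ketone (a poorer electrophile than the ketene) should secure, while regiochemistry on the phenol does not arise because all C–H/OH pairs of phloroglucinol are equivalent and a second condensation is held back by the excess of 9 and the deactivated ring A of 12. The three benzyl ethers are essential here, because a free 5''- or 7''-OH ortho to the ketoester carbon would lactonise to a benzofuranone, and benzyl aryl ethers should not be homolysed at this temperature within the short heating time.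

**Step 7**
Reactants: 12 tribenzyl ether of the target
Product: 13 3-[5,7-dihydroxy-2-(4-hydroxyphenyl)-4-oxo-4H-chromen-6-yl]-5,7-dihydroxy-2-(4-methoxyphenyl)-4H-chromen-4-one (target, CNP0273516.0)
Conditions: H2 (1 atm), 10% Pd/C, THF–MeOH, rt
Reagents that add atoms: none
Why: Catalytic hydrogenolysis of benzyl aryl ethers, under which the aryl methyl ether and the conjugated C2=C3 bonds of both flavone units should be inert at 1 atm and room temperature.

**Compound list**
1 | apigenin | O=c1cc(-c2ccc(O)cc2)oc2cc(O)cc(O)c12 | starting material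
2 | 7-(benzyloxy)-2-[4-(benzyloxy)phenyl]-5-hydroxy-4H-chromen-4-one | O=c1cc(-c2ccc(OCc3ccccc3)cc2)oc2cc(OCc3ccccc3)cc(O)c12 | intermediate
3 | 7-(benzyloxy)-2-[4-(benzyloxy)phenyl]-5-hydroxy-6-iodo-4H-chromen-4-one | O=c1cc(-c2ccc(OCc3ccccc3)cc2)oc2cc(OCc3ccccc3)c(I)c(O)c12 | intermediate
4 | 5,7-bis(benzyloxy)-2-[4-(benzyloxy)phenyl]-6-iodo-4H-chromen-4-one | O=c1cc(-c2ccc(OCc3ccccc3)cc2)oc2cc(OCc3ccccc3)c(I)c(OCc3ccccc3)c12 | intermediate
5 | ethyl 2-{5,7-bis(benzyloxy)-2-[4-(benzyloxy)phenyl]-4-oxo-4H-chromen-6-yl}acetate | CCOC(=O)Cc1c(OCc2ccccc2)cc2oc(-c3ccc(OCc4ccccc4)cc3)cc(=O)c2c1OCc1ccccc1 | intermediate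
6 | 4-methoxybenzoyl chloride | COc1ccc(cc1)C(Cl)=O | starting material
7 | lithium enolate of ester 5 (not isolated) | CCOC(O[Li])=Cc1c(OCc2ccccc2)cc2oc(-c3ccc(OCc4ccccc4)cc3)cc(=O)c2c1OCc1ccccc1 | intermediate
8 | ethyl 2-{5,7-bis(benzyloxy)-2-[4-(benzyloxy)phenyl]-4-oxo-4H-chromen-6-yl}-3-(4-methoxyphenyl)-3-oxopropanoate (racemic) | CCOC(=O)C(C(=O)c1ccc(OC)cc1)c1c(OCc2ccccc2)cc2oc(-c3ccc(OCc4ccccc4)cc3)cc(=O)c2c1OCc1ccccc1 | intermediate
9 | phloroglucinol | Oc1cc(O)cc(O)c1 | starting material
10 | 2-(tri-O-benzylapigenin-6-yl)-3-(4-methoxyphenyl)-3-oxoprop-1-en-1-one, the aroylketene (not isolated) | O=C=C(C(=O)c1ccc(OC)cc1)c1c(OCc2ccccc2)cc2oc(-c3ccc(OCc4ccccc4)cc3)cc(=O)c2c1OCc1ccccc1 | intermediate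
11 | 2-(tri-O-benzylapigenin-6-yl)-1-(4-methoxyphenyl)-3-(2,4,6-trihydroxyphenyl)propane-1,3-dione (not isolated) | Oc1cc(O)c(C(=O)C(C(=O)c2ccc(OC)cc2)c2c(OCc3ccccc3)cc3oc(-c4ccc(OCc5ccccc5)cc4)cc(=O)c3c2OCc2ccccc2)c(O)c1 | intermediate
12 | 3-{5,7-bis(benzyloxy)-2-[4-(benzyloxy)phenyl]-4-oxo-4H-chromen-6-yl}-5,7-dihydroxy-2-(4-methoxyphenyl)-4H-chromen-4-one | COc1ccc(cc1)-c1oc2cc(O)cc(O)c2c(=O)c1-c1c(OCc2ccccc2)cc2oc(-c3ccc(OCc4ccccc4)cc3)cc(=O)c2c1OCc1ccccc1 | intermediate
13 | 3-[5,7-dihydroxy-2-(4-hydroxyphenyl)-4-oxo-4H-chromen-6-yl]-5,7-dihydroxy-2-(4-methoxyphenyl)-4H-chromen-4-one | COc1ccc(-c2oc3cc(O)cc(O)c3c(=O)c2-c2c(O)cc3oc(-c4ccc(O)cc4)cc(=O)c3c2O)cc1 | target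

**Total step count:** 7
**Longest linear sequence:** 7 steps (apigenin 1 to target 13)

**Steps most likely to fail**

1. Step 6 (Mentzer condensation). The ketene may be diverted before it acylates the phenol carbon: the released water can hydrolyse the ester and lead to decarboxylation, an ortho benzyloxy oxygen can capture the ketene, or benzyl groups can be lost in the hot phenolic medium, after which the freed phenol lactonises. The fallback builds ring C stepwise at low temperature. It sets out from iodide 4, which is cyanomethylated (Me3SiCH2CN, ZnF2, Pd2(dba)3, Xantphos, DMF, 90 °C) to 2-(tri-O-benzylapigenin-6-yl)acetonitrile F1. Hoesch acylation of phloroglucinol 9 with F1 (ZnCl2, HCl gas, Et2O–dioxane, 0 °C; then hot water) should give the deoxybenzoin 2-(tri-O-benzylapigenin-6-yl)-1-(2,4,6-trihydroxyphenyl)ethanone F2. One-pot aroylation, Baker–Venkataraman acyl shift and cyclodehydration with excess 6 (K2CO3, acetone, reflux) should give the 5,7-bis(4-methoxybenzoate) of 12, F3. Methanolysis of the two aryl esters (K2CO3, MeOH–THF, rt) returns to the route at 12.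

2. Step 4 (Reformatsky coupling). Transmetalation of the zinc enolate onto the di-ortho-substituted arylpalladium may be slow, so that protodeiodination of 4 and self-condensation of the zinc reagent win. The fallback sets out from 4 and installs the two-carbon chain by allylation and oxidative cleavage. Stille coupling with allyltributylstannane (Pd(PPh3)4, CuI cat., DMF, 80 °C) should give 6-allyl-5,7,4'-tri-O-benzylapigenin F4. Lemieux–Johnson cleavage (OsO4 cat., NaIO4, 2,6-lutidine, dioxane–H2O) should give the arylacetaldehyde F5. Pinnick oxidation (NaClO2, NaH2PO4, 2-methyl-2-butene, t-BuOH–H2O) should give the arylacetic acid F6. Esterification (EtI, K2CO3, DMF) returns to the route at 5.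

3. Step 5 (C-aroylation). The hindered enolate may be acylated on oxygen (ketene acetal ester), or the amide base may consume the acid chloride. The fallback sets out from 5 and replaces acylation by aldol addition and oxidation. Enolate 7 (LiN(SiMe3)2, THF, −78 °C) is added to 4-methoxybenzaldehyde to give ethyl 2-(tri-O-benzylapigenin-6-yl)-3-hydroxy-3-(4-methoxyphenyl)propanoate F7 as a diastereomer mixture. Dess–Martin oxidation (CH2Cl2, NaHCO3, rt) returns to the route at 8.

**Further compounds**
F1 | step 6 | 2-{5,7-bis(benzyloxy)-2-[4-(benzyloxy)phenyl]-4-oxo-4H-chromen-6-yl}acetonitrile | N#CCc1c(OCc2ccccc2)cc2oc(-c3ccc(OCc4ccccc4)cc3)cc(=O)c2c1OCc1ccccc1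
F2 | step 6 | 2-{5,7-bis(benzyloxy)-2-[4-(benzyloxy)phenyl]-4-oxo-4H-chromen-6-yl}-1-(2,4,6-trihydroxyphenyl)ethan-1-one | Oc1cc(O)c(C(=O)Cc2c(OCc3ccccc3)cc3oc(-c4ccc(OCc5ccccc5)cc4)cc(=O)c3c2OCc2ccccc2)c(O)c1
F3 | step 6 | 5,7-bis-O-(4-methoxybenzoyl) derivative of 12 | COc1ccc(cc1)-c1oc2cc(OC(=O)c3ccc(OC)cc3)cc(OC(=O)c3ccc(OC)cc3)c2c(=O)c1-c1c(OCc2ccccc2)cc2oc(-c3ccc(OCc4ccccc4)cc3)cc(=O)c2c1OCc1ccccc1
F4 | step 4 | 6-allyl-5,7-bis(benzyloxy)-2-[4-(benzyloxy)phenyl]-4H-chromen-4-one | C=CCc1c(OCc2ccccc2)cc2oc(-c3ccc(OCc4ccccc4)cc3)cc(=O)c2c1OCc1ccccc1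
F5 | step 4 | 2-{5,7-bis(benzyloxy)-2-[4-(benzyloxy)phenyl]-4-oxo-4H-chromen-6-yl}acetaldehyde | O=CCc1c(OCc2ccccc2)cc2oc(-c3ccc(OCc4ccccc4)cc3)cc(=O)c2c1OCc1ccccc1
F6 | step 4 | 2-{5,7-bis(benzyloxy)-2-[4-(benzyloxy)phenyl]-4-oxo-4H-chromen-6-yl}acetic acid | OC(=O)Cc1c(OCc2ccccc2)cc2oc(-c3ccc(OCc4ccccc4)cc3)cc(=O)c2c1OCc1ccccc1
F7 | step 5 | ethyl 2-{5,7-bis(benzyloxy)-2-[4-(benzyloxy)phenyl]-4-oxo-4H-chromen-6-yl}-3-hydroxy-3-(4-methoxyphenyl)propanoate (diastereomer mixture) | CCOC(=O)C(C(O)c1ccc(OC)cc1)c1c(OCc2ccccc2)cc2oc(-c3ccc(OCc4ccccc4)cc3)cc(=O)c2c1OCc1ccccc1
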